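**Strategy.** The cis‑3,4‑diol of ring A (C10–C1–C2–C3–C4–C5) is read as a masked 1,6‑dicarbonyl: C3 aldehyde plus C4 methyl ketone. A SmI2 pinacol cyclisation forms the C3–C4 bond, closes ring A as the final ring and sets both carbinol centres, with O3/O4 cis and the C4 oxygen axial, syn to the C10 methyl. The precursor is a ketal‑protected cyclohexanone carrying trans 3‑oxopropyl (on quaternary C10) and acetyl (on C5) groups. It comes from (+)‑verbenone by conjugate addition, cyclobutane C–C cleavage and double ozonolysis, so both ring‑fusion stereocentres derive from the pinane. Ring B is finished by acylations, acetone aldol, dehydration and dienolate hydroxylation.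

Key step: step 5

Remark: eudesmane numbering (C1–C15) is used for ring atoms throughout; the target is (3S,4R,5R,7S,10R), i.e. 3β‑OAng, 4β‑OAc, 4α‑Me, 5α‑H, 7α‑OH, 10β‑Me.
Remark: (1R,5R)‑(+)‑verbenone is assumed to be purchasable (it is the allylic oxidation product of (+)‑α‑pinene).
Remark: steps 3 and 5 are two‑stage operations run without isolating the first‑stage product; the C7 configuration in 16–18 is of no consequence because C7 becomes trigonal in 19 and 20.

Step 1
Reactants: 1 (1R,5R)‑(+)‑verbenone; 2 but‑3‑en‑1‑ylmagnesium bromide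
Product: 4 (1R,4R,5R)‑4‑(but‑3‑en‑1‑yl)‑4,6,6‑trimethylbicyclo[3.1.1]heptan‑2‑one, via bromomagnesium enolate 3 (not isolated)
Conditions: CuBr·SMe2 (10 mol %), THF, −40 → 0 °C; then 1 M HCl
Reagents that add atoms: but‑3‑en‑1‑ylmagnesium bromide (2), C=CCC[Mg]Br
Why: copper‑catalysed conjugate addition of a Grignard reagent to the β‑methyl enone, in which the nucleophile should reach C4 of the pinane from the CH2‑bridge face, anti to the gem‑dimethyl bridge, so that the quaternary centre (future C10) is set as 4R next to the existing C5 centre.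

Step 2
Reactants: 4 adduct ketone
Product: 5 (4S,5R)‑5‑(but‑3‑en‑1‑yl)‑5‑methyl‑4‑(prop‑1‑en‑2‑yl)cyclohex‑1‑en‑1‑yl acetate
Conditions: Ac2O, BF3·OEt2 (20 mol %), CH2Cl2, −20 → 0 °C, short reaction time; NaHCO3 quench
Reagents that add atoms: acetic anhydride, CC(=O)OC(C)=O
Why: Lewis acid/anhydride‑induced Grob‑type fragmentation of a nopinone‑type cyclobutyl ketone, in which O‑acylation lets the strained bridgehead–CMe2 bond break to the enol acetate and a tertiary cation that should lose a methyl proton (acetate capture and the tetrasubstituted olefin are disfavoured by the adjacent quaternary carbon); no stereocentre is touched, so the trans C5/C10 relationship is inherited from 4.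

Step 3
Reactants: 5 enol acetate
Product: 7 (7R,8S)‑7‑(but‑3‑en‑1‑yl)‑7‑methyl‑8‑(prop‑1‑en‑2‑yl)‑1,4‑dioxaspiro[4.5]decane, via ketone 6 (not isolated)
Conditions: K2CO3 (cat.), MeOH, 0 °C → rt; concentrate; then HOCH2CH2OH, PPTS (cat.), benzene, reflux (Dean–Stark)
Reagents that add atoms: ethane‑1,2‑diol, OCCO
Why: methanolysis of the enol ester releases the C8 ketone, which is then acetalised under mild PPTS catalysis so that C8 cannot act as an acceptor in step 5 and the isopropenyl group is not isomerised.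

Step 4
Reactants: 7 ketal diene
Product: 9 3‑[(7R,8R)‑8‑acetyl‑7‑methyl‑1,4‑dioxaspiro[4.5]decan‑7‑yl]propanal, via bis‑ozonide 8 (not isolated)
Conditions: O3, CH2Cl2, −78 °C; then PPh3, −78 °C → rt
Reagents that add atoms: ozone, [O-][O+]=O
Why: ozonolysis with reductive work‑up cleaves both terminal alkenes in one operation, turning isopropenyl into the C4 methyl ketone and butenyl into the C3 aldehyde under neutral conditions that should not epimerise C5.

Step 5
Reactants: 9 keto‑aldehyde
Product: 11 (4aR,5R,6S,8aR)‑5,6‑dihydroxy‑5,8a‑dimethyloctahydronaphthalen‑2(1H)‑one (3β,4β‑dihydroxy‑11,12,13‑trinoreudesman‑8‑one), via diol ketal 10 (not isolated)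
Conditions: SmI2 (2.5 equiv), t‑BuOH (2 equiv), THF, high dilution, −78 → 0 °C; then 1 M HCl, THF, rt
Reagents that add atoms: water, O
Why: SmI2 reduces the aldehyde C3 to a samarium(III) ketyl, which adds to the Sm‑coordinated methyl ketone carbon C4 (6‑exo‑trig onto C=O), and the second equivalent reduces the resulting oxygen radical, so ring A closes through the C3–C4 bond as a samarium‑bridged cis‑diolate. The closest known reaction type is the SmI2‑mediated intramolecular ketone–aldehyde pinacol coupling, which gives cis‑cycloalkane‑1,2‑diols. The ring should close in a chair on the fixed trans C5/C10 scaffold, with tether and acetyl both equatorial on ring B. C4 is controlled by the C10 methyl: the C4 methyl takes the equatorial (α) site and the smaller O–Sm the axial (β) site, avoiding a 1,3‑diaxial methyl/methyl contact; C3 is controlled by chelation, the bridging samarium holding O3 cis to O4, i.e. 3β‑equatorial. The step needs chemoselectivity (the ketyl must find C4 and not the ring‑B carbonyl or a second molecule), which the C8 ketal and high dilution secure, and it needs C5 to stay unepimerised, which the non‑basic medium secures. Aqueous acid in the second stage then unmasks the C8 ketone.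

Step 6
Reactants: 11 diol ketone; 12 angelic acid
Product: 13 3β‑angeloyloxy‑4β‑hydroxy‑11,12,13‑trinoreudesman‑8‑one (3S,4R,5R,10R)
Conditions: 12, 2,4,6‑trichlorobenzoyl chloride, Et3N, toluene, rt; then 11, 75 °C (no DMAP)
Reagents that add atoms: angelic acid (12), C/C=C(/C)C(=O)O
Why: Yamaguchi‑type esterification through the mixed anhydride, which should acylate only the secondary equatorial C3 hydroxyl (the tertiary axial C4 hydroxyl is too hindered) and, without nucleophilic catalyst, should keep the Z geometry of the angelate.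

Step 7
Reactants: 13 mono‑angelate
Product: 14 4β‑acetoxy‑3β‑angeloyloxy‑11,12,13‑trinoreudesman‑8‑one
Conditions: Ac2O, Et3N, DMAP (1 equiv), CH2Cl2, 40 °C
Reagents that add atoms: acetic anhydride, CC(=O)OC(C)=O
Why: DMAP‑mediated acyl transfer (Steglich‑type acetylation) onto the only remaining hydroxyl, the tertiary axial C4–OH, under conditions that leave the ketone and the already formed angelate untouched.

Step 8
Reactants: 14 keto diester; 15 acetone
Product: 17 4β‑acetoxy‑3β‑angeloyloxy‑11‑hydroxyeudesman‑8‑one (drawn 7R), via lithium enolate 16 (not isolated)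
Conditions: LDA (1.05 equiv), THF, −78 °C; acetone (3 equiv), −78 °C; AcOH quench at −78 °C
Reagents that add atoms: acetone (15), CC(C)=O
Why: kinetic deprotonation should occur at C7, the unhindered α‑methylene, rather than at neopentyl C9 or the much less acidic ester α‑positions, and the lithium enolate undergoes aldol addition to acetone; the new C7 centre is erased in the next step.

Step 9
Reactants: 17 β‑hydroxy ketone
Product: 19 4β‑acetoxy‑3β‑angeloyloxyeudesm‑7(11)‑en‑8‑one, via sulfamate ester 18 (not isolated)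
Conditions: methyl N‑(triethylammoniosulfonyl)carbamate (Burgess reagent), benzene, 50 °C
Reagents that add atoms: none
Why: Burgess dehydration of a tertiary β‑hydroxy ketone (syn‑elimination of the sulfamate, assisted by the acidic C7–H) should give the conjugated isopropylidene enone under neutral conditions that spare both esters.

Step 10
Reactants: 19 isopropylidene enone
Product: 21 4β‑acetoxy‑3β‑angeloyloxy‑7α‑hydroxyeudesm‑11‑en‑8‑one (target, 3S,4R,5R,7S,10R), via potassium dienolate 20 (not isolated)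
Conditions: KHMDS (1.0 equiv), THF, −78 → −40 → −78 °C; 2‑(phenylsulfonyl)‑3‑phenyloxaziridine, −78 °C; AcOH quench at −78 °C
Reagents that add atoms: 2‑(phenylsulfonyl)‑3‑phenyloxaziridine, O=S(=O)(N1OC1c1ccccc1)c1ccccc1
Why: the through‑conjugated potassium dienolate (γ‑deprotonation of an isopropylidene methyl, reached by equilibration) is oxidised at its α‑carbon C7 by the N‑sulfonyloxaziridine (deconjugative enolate α‑hydroxylation), the oxidant approaching axially on the α‑face, anti to the C10 methyl, which should give 7α‑OH with the isopropenyl group equatorial.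

**Compound list**

1 | (1R,5R)‑(+)‑verbenone, (1R,5R)‑4,6,6‑trimethylbicyclo[3.1.1]hept‑3‑en‑2‑one | CC1=CC(=O)[C@@H]2C[C@H]1C2(C)C | starting material
2 | but‑3‑en‑1‑ylmagnesium bromide | C=CCC[Mg]Br | starting material
3 | bromomagnesium enolate of 4 | C=CCC[C@]1(C)C=C(O[Mg]Br)[C@@H]2C[C@H]1C2(C)C | intermediate (not isolated)
4 | (1R,4R,5R)‑4‑(but‑3‑en‑1‑yl)‑4,6,6‑trimethylbicyclo[3.1.1]heptan‑2‑one | C=CCC[C@]1(C)CC(=O)[C@@H]2C[C@H]1C2(C)C | intermediate
5 | (4S,5R)‑5‑(but‑3‑en‑1‑yl)‑5‑methyl‑4‑(prop‑1‑en‑2‑yl)cyclohex‑1‑en‑1‑yl acetate | CC(=O)OC1=CC[C@@H](C(C)=C)[C@](C)(CCC=C)C1 | intermediate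
6 | (3R,4S)‑3‑(but‑3‑en‑1‑yl)‑3‑methyl‑4‑(prop‑1‑en‑2‑yl)cyclohexan‑1‑one | O=C1CC[C@@H](C(C)=C)[C@](C)(CCC=C)C1 | intermediate (not isolated)
7 | (7R,8S)‑7‑(but‑3‑en‑1‑yl)‑7‑methyl‑8‑(prop‑1‑en‑2‑yl)‑1,4‑dioxaspiro[4.5]decane | O1CCOC12CC[C@@H](C(C)=C)[C@](C)(CCC=C)C2 | intermediate
8 | bis‑ozonide of 7 (two 1,2,4‑trioxolanes, trioxolane carbons of undefined configuration) | O1CCOC12CC[C@@H](C3(C)OCOO3)[C@](C)(CCC3OCOO3)C2 | intermediate (not isolated)
9 | 3‑[(7R,8R)‑8‑acetyl‑7‑methyl‑1,4‑dioxaspiro[4.5]decan‑7‑yl]propanal | O1CCOC12CC[C@@H](C(C)=O)[C@](C)(CCC=O)C2 | intermediate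
10 | 8,8‑ethylenedioxy‑11,12,13‑trinoreudesmane‑3β,4β‑diol (3S,4R,5R,10R) | C1C[C@@H]2[C@](C)(CC[C@H](O)[C@]2(C)O)CC13OCCO3 | intermediate (not isolated)
11 | (4aR,5R,6S,8aR)‑5,6‑dihydroxy‑5,8a‑dimethyloctahydronaphthalen‑2(1H)‑one | C1C[C@@H]2[C@](C)(CC[C@H](O)[C@]2(C)O)CC1=O | intermediate
12 | angelic acid, (Z)‑2‑methylbut‑2‑enoic acid | C/C=C(/C)C(=O)O | starting material
13 | 3β‑angeloyloxy‑4β‑hydroxy‑11,12,13‑trinoreudesman‑8‑one | C1C[C@@H]2[C@](C)(CC[C@H](OC(=O)/C(C)=C\C)[C@]2(C)O)CC1=O | intermediate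
14 | 4β‑acetoxy‑3β‑angeloyloxy‑11,12,13‑trinoreudesman‑8‑one | C1C[C@@H]2[C@](C)(CC[C@H](OC(=O)/C(C)=C\C)[C@]2(C)OC(C)=O)CC1=O | intermediate
15 | acetone | CC(C)=O | starting material
16 | lithium Δ7‑enolate of 14 | C=1C[C@@H]2[C@](C)(CC[C@H](OC(=O)/C(C)=C\C)[C@]2(C)OC(C)=O)CC=1O[Li] | intermediate (not isolated)
17 | 4β‑acetoxy‑3β‑angeloyloxy‑11‑hydroxyeudesman‑8‑one (7R drawn, side chain equatorial) | CC(C)(O)[C@H]1C[C@@H]2[C@](C)(CC[C@H](OC(=O)/C(C)=C\C)[C@]2(C)OC(C)=O)CC1=O | intermediate
18 | triethylammonium N‑(methoxycarbonyl)sulfamate ester of the C11 hydroxyl of 17 | COC(=O)[N-]S(=O)(=O)OC(C)(C)[C@H]1C[C@@H]2[C@](C)(CC[C@H](OC(=O)/C(C)=C\C)[C@]2(C)OC(C)=O)CC1=O.CC[NH+](CC)CC | intermediate (not isolated)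
19 | 4β‑acetoxy‑3β‑angeloyloxyeudesm‑7(11)‑en‑8‑one | CC(C)=C1C[C@@H]2[C@](C)(CC[C@H](OC(=O)/C(C)=C\C)[C@]2(C)OC(C)=O)CC1=O | intermediate
20 | potassium 7,11(12)‑dienolate of 19 | C=C(C)C=1C[C@@H]2[C@](C)(CC[C@H](OC(=O)/C(C)=C\C)[C@]2(C)OC(C)=O)CC=1[O-].[K+] | intermediate (not isolated)
21 | 4β‑acetoxy‑3β‑angeloyloxy‑7α‑hydroxyeudesm‑11‑en‑8‑one (CNP0381775.1) | C=C(C)[C@@]1(O)C[C@@H]2[C@](C)(CC[C@H](OC(=O)/C(C)=C\C)[C@]2(C)OC(C)=O)CC1=O | target

**Count.** Total steps: 10. Longest linear sequence: 10 steps (from 1).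

**Steps most likely to fail**

Step 2 (fate of the tertiary cation). The cation may be captured by acetate, or may shift or isomerise, instead of losing a methyl proton; the terminal alkene may also be attacked under Lewis acid. The fallback sets out from 4 and returns at 7, and it accepts capture on purpose. With Ac2O, BF3·OEt2 and Zn(OAc)2 the fragmentation should give (4R,5R)‑4‑(2‑acetoxypropan‑2‑yl)‑5‑(but‑3‑en‑1‑yl)‑5‑methylcyclohex‑1‑en‑1‑yl acetate F1. Methanolysis (K2CO3, MeOH) followed by ethane‑1,2‑diol/PPTS should give the ketal tertiary acetate 2‑[(7R,8R)‑7‑(but‑3‑en‑1‑yl)‑7‑methyl‑1,4‑dioxaspiro[4.5]decan‑8‑yl]propan‑2‑yl acetate F2. LiAlH4 then cleaves the hindered acetate to the tertiary alcohol 2‑[(7R,8R)‑7‑(but‑3‑en‑1‑yl)‑7‑methyl‑1,4‑dioxaspiro[4.5]decan‑8‑yl]propan‑2‑ol F3. SOCl2/pyridine at 0 °C (E2 from the accessible methyl hydrogens, the ring C–H being shielded by the quaternary carbon) should deliver 7.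

Step 5 (key step). The coupling may proceed without chelation and give the wrong relative configuration; the aldehyde may simply be reduced; or C5 may epimerise before ring closure. The fallback sets out from 9 and returns at 10, and it replaces the reductive coupling by a redox‑neutral one. An N‑heterocyclic‑carbene‑catalysed intramolecular crossed aldehyde–ketone benzoin reaction (triazolium precatalyst, Et3N) should give 8,8‑ethylenedioxy‑4β‑hydroxy‑11,12,13‑trinoreudesman‑3‑one F4, again with the C4 methyl equatorial. NaBH4 in MeOH at −40 °C (axial hydride delivery from the α‑face) should then give the 3β‑alcohol 10, which the acid stage of step 5 converts to 11.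

Step 10 (site and face of the oxidation). Deprotonation may occur at C9 (cross‑conjugated enolate) or at an ester, or the oxidant may attack the β‑face; the tertiary α‑ketol alkoxide may also rearrange if warmed. The fallback sets out from 19 and returns at 21, and it avoids base altogether. A Schenck ene reaction of the s‑cis isopropylidene enone with singlet oxygen (O2, tetraphenylporphyrin, hν, CH2Cl2, 0 °C) should place the oxygen on C7 with shift of the double bond to C11–C12, giving 4β‑acetoxy‑3β‑angeloyloxy‑7α‑hydroperoxyeudesm‑11‑en‑8‑one F5. PPh3 then reduces the hydroperoxide to 21.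

**Further compounds**

F1 | step 2 | (4R,5R)‑4‑(2‑acetoxypropan‑2‑yl)‑5‑(but‑3‑en‑1‑yl)‑5‑methylcyclohex‑1‑en‑1‑yl acetate | CC(=O)OC1=CC[C@@H](C(C)(C)OC(C)=O)[C@](C)(CCC=C)C1
F2 | step 2 | 2‑[(7R,8R)‑7‑(but‑3‑en‑1‑yl)‑7‑methyl‑1,4‑dioxaspiro[4.5]decan‑8‑yl]propan‑2‑yl acetate | O1CCOC12CC[C@@H](C(C)(C)OC(C)=O)[C@](C)(CCC=C)C2
F3 | step 2 | 2‑[(7R,8R)‑7‑(but‑3‑en‑1‑yl)‑7‑methyl‑1,4‑dioxaspiro[4.5]decan‑8‑yl]propan‑2‑ol | O1CCOC12CC[C@@H](C(C)(C)O)[C@](C)(CCC=C)C2
F4 | step 5 | 8,8‑ethylenedioxy‑4β‑hydroxy‑11,12,13‑trinoreudesman‑3‑one (4R,5R,10R) | C1C[C@@H]2[C@](C)(CCC(=O)[C@]2(C)O)CC13OCCO3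
F5 | step 10 | 4β‑acetoxy‑3β‑angeloyloxy‑7α‑hydroperoxyeudesm‑11‑en‑8‑one | C=C(C)[C@@]1(OO)C[C@@H]2[C@](C)(CC[C@H](OC(=O)/C(C)=C\C)[C@]2(C)OC(C)=O)CC1=O
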